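1. Judge the cold flask, autumn, by slope, which serves while [growing radical] holds steady and side product takes up no chains. The uptake is the fraction of the charged free monomer entering chains per minute. In the candidate step where growing radical adds free monomer, and while [free monomer] stays near its charge, the uptake is a pseudo-first-order constant proportional to [growing radical]. So [growing radical] is the concentration to watch.

| flask | free monomer | protic impurity | initiator | temperature | remark | time |
|---|---|---|---|---|---|---|
| green | 0.10 M | 0.010 M | 0.30 mM | −40 °C | run made earlier |  |
| amber | 0.15 M | 0.010 M | 0.30 mM | 10 °C | run made earlier |  |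
| grey | 0.20 M | 0.010 M | 0.15 mM | −40 °C | run made earlier |  |
| summer | 0.20 M | 0.0100 M | 0.30 mM | 25 °C |  | 20 min |
| dusk | 0.20 M | 0.0100 M | 0.30 mM | 55 °C |  | 20 min |
| autumn | 0.20 M | 0.0100 M | 0.30 mM | −35 °C |  | 20 min |
| spring | 0.20 M | 0.0100 M | 0.30 mM | −5 °C |  | 20 min |

| run | time / min | monomer in chains / % |
|---|---|---|
| green | 25.0 | 0.2 |
| green | 50.0 | 0 |
| green | 80.0 | 0 |
| green | 150 | 0.4 |
| green | 300 | 0.9 |
| amber | 5.00 | 4.0 |
| amber | 10.0 | 6.1 |
| amber | 15.0 | 9.8 |
| amber | 20.0 | 13.4 |
| amber | 25.0 | 16.2 |
| grey | 60.0 | 0.3 |
| grey | 120 | 2.9 |
| grey | 180 | 0 |
| grey | 240 | 0.6 |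
| grey | 300 | 1.6 |

(standard deviation of a reading: 1 percentage point)

- percent here means free monomer units held: one side product counts as two
- what is said of monomer in chains includes crystals
- crystals is a solid; its amount is given per volume of the solution
- candidate steps: free monomer + monomer in chains -> side product; 2 growing radical -> dead chain; protic impurity + free monomer -> quenched substrate; crystals <-> monomer in chains; initiator -> 2 initiating radical; free monomer + initiating radical -> growing radical + monomer in chains; free monomer + growing radical -> monomer in chains + growing radical

* which flask leads in amount of monomer in chains, in percent of the free monomer charged ("all alike" within 1.5 percentage points) (summer / dusk / autumn / spring / all alike)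
* how much monomer in chains is there at the end, in percent of the free monomer charged: summer
* how much monomer in chains is there at the end, in percent of the free monomer charged: dusk
* how much monomer in chains is there at the end, in percent of the free monomer charged: autumn
* how much monomer in chains is there at the end, in percent of the free monomer charged: spring

2. Autumn looks nearly the same as grey: both hold 0.20 M free monomer and both are cold. Autumn stands at −35 °C against −40 °C and holds twice the initiator.

3. The cold runs barely rise above the scatter of 1 percentage point, so the last green and grey readings are averaged. This gives the cold uptake, the mean last reading divided by its time: 4.17 × 10⁻⁵ /min, a poorly defined reading.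

4. Grey ran 15.0 times as long as autumn, so grey can reach 1.6 % while autumn stays far lower. My own reckoning for autumn is the cold uptake times 20 min, or 0.0833 %, an estimate that may run low, since autumn is warmer than green and grey. Amber's uptake at 10 °C, read from its last reading, is 0.00648 /min, or 156 times the cold one.

5. The forecast gives 40 % for summer, 78 % for dusk, 0.15 % for autumn and 3.7 % for spring: “Dusk should still lead”. Its autumn figure lies above my estimate.

6. Summer leads at 28.4 %. Dusk ends at 4.79 % beside 42.4 % side product, spring at 4.06 %, and autumn at 0.194 %.

    free monomer + monomer in chains → side product (k = 0.0500 /M/min, Ea = 76.0 kJ/mol)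
    2 growing radical → dead chain (k = 9.00 × 10⁸ /M/s, Ea = 8.00 kJ/mol)
    protic impurity + free monomer → quenched substrate (k = 20.0 /M/min, Ea = 63.0 kJ/mol)
    crystals ⇌ monomer in chains, rate k4*(cs4 - [monomer in chains]) while solid is left; crystals form when [monomer in chains] > cs4 (solubility = 0.140 M, k = 1.70 /min)
    initiator → 2 initiating radical (k = 0.0590 /min, Ea = 82.0 kJ/mol)
    free monomer + initiating radical → growing radical + monomer in chains (k = 6.40 × 10⁵ /M/s, Ea = 26.0 kJ/mol)
    free monomer + growing radical → monomer in chains + growing radical, rate k7*[growing radical]*[free monomer] (k = 24000 /M/s, Ea = 18.0 kJ/mol)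
    (constants at 25 °C)

7. In autumn the initiator's half-life by its own step, 820 h, far exceeds the 20 min of the run, and [growing radical] reads 4.21 × 10⁻¹⁰ M at 20.0 min and 4.21 × 10⁻¹⁰ M at 200 min. Autumn's uptake is 9.69 × 10⁻⁵ /min, which is 2.32 times the cold uptake, and the same flask read at 8.0 min holds 0.0775 %, again 2.32 times the cold uptake.

The runs were generated by integration for an exercise, noise included.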